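**Retrosynthetic overview**

1. 21 ⇐ 4,8-dione 18: 1,2-reduction of the C4 carbonyl from the face of the C8 bridge, acetylation, release of the phenol.
2. 18 ⇐ cyclopentenone 12 + aldehyde 14 in one operation: C5–C6 (Mukaiyama aldol), C6–C7 (cation–olefin closure of ring B = C1–C8–C5–C6–C7) and C1–C2 (pinacol shift of C2 from C8 to C1).
3. The six-membered ring C1–C2–C3–C4–C5–C8 is thus never closed as such: it is ring A of 12 (five-membered, C2–C3–C4–C5–C8), enlarged by insertion of C1 between C8 and C2.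
4. Enabling feature: the C8 ketone lies between two quaternary bridgeheads, C1 bearing the vinylic C2 and C5 bearing C6; C6 is benzylic to an electron-rich aryl ring and joined to C1 through C7, so a C6 cation, a C1=C7 alkene on a C8 carbinol and a 1,2-shift of C2 account for both rings.
5. 12 ⇐ (R)-4-silyloxycyclopentenone 1: alkynyl addition/anti-allylmagnesiation (C8 centre, E-alkene), C4 oxidation, methoxylation at C3 and C5; ring order: ring A (bought) → ring B closed and ring A enlarged together in step 10.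

Key step: step 10

Remark on the chemistry: C4 is kept at the ketone level through the key step and reduced afterwards; 11 and 12 are used as mixtures of C5 epimers because C5 is made planar again in step 10; atom numbers C1–C8 are those of the bicyclo[3.2.1]oct-2-ene core of the target (C1 allyl bridgehead, C2=C3, C4 acetoxy carbon, C5 methoxy bridgehead, C6 aryl carbon, C7 methyl carbon, C8 bridging carbonyl) and are used for the same atoms in all intermediates.

**Route**

Step 1
Reactants: 1 (4R)-4-[(tert-butyldimethylsilyl)oxy]cyclopent-2-en-1-one; 2 prop-1-yn-1-ylmagnesium bromide; 3 allylmagnesium bromide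
Product: 5 (1S,4R)-4-[(tert-butyldimethylsilyl)oxy]-1-[(2E)-hexa-2,5-dien-3-yl]cyclopent-2-en-1-ol, via bromomagnesium propargylic alkoxide 4 (not isolated)
Conditions: 2 (1.2 equiv), THF, −78 → 0 °C; then 3 (3 equiv), CuI (10 mol %), 0 → 45 °C; H2O
Reagents that add atoms: none
Why: Grignard 1,2-addition anti to the 4-silyloxy group sets the tertiary carbinol centre, and the magnesium alkoxide 4 then directs the known CuI-catalysed anti-carbomagnesiation of the alkyne (allyl to the proximal carbon, magnesium chelated at the distal one), so that protonation should give the E-trisubstituted alkene.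

Step 2
Reactants: 5 (1S,4R)-4-[(tert-butyldimethylsilyl)oxy]-1-[(2E)-hexa-2,5-dien-3-yl]cyclopent-2-en-1-ol
Product: 6 (1S,4R)-1-[(2E)-hexa-2,5-dien-3-yl]cyclopent-2-ene-1,4-diol
Conditions: Bu4NF, THF, 0 °C
Reagents that add atoms: none
Why: Fluoride-induced desilylation, driven by the Si–F bond, frees the secondary allylic alcohol without touching the tertiary alcohol or its stereocentre.

Step 3
Reactants: 6 (1S,4R)-1-[(2E)-hexa-2,5-dien-3-yl]cyclopent-2-ene-1,4-diol
Product: 7 (4S)-4-[(2E)-hexa-2,5-dien-3-yl]-4-hydroxycyclopent-2-en-1-one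
Conditions: MnO2, CH2Cl2, rt
Reagents that add atoms: none
Why: MnO2 oxidises only the secondary allylic alcohol (allylic alcohol oxidation), the tertiary carbinol cannot be oxidised, and the enone formed makes later ionisation of the tertiary C8–O bond unfavourable.

Step 4
Reactants: 7 (4S)-4-[(2E)-hexa-2,5-dien-3-yl]-4-hydroxycyclopent-2-en-1-one
Product: 8 (4S)-4-[(tert-butyldimethylsilyl)oxy]-4-[(2E)-hexa-2,5-dien-3-yl]cyclopent-2-en-1-one
Conditions: TBSOTf, 2,6-lutidine, CH2Cl2, −78 → 0 °C
Reagents that add atoms: tert-butyldimethylsilyl trifluoromethanesulfonate CC(C)(C)[Si](C)(C)OS(=O)(=O)C(F)(F)F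
Why: Silyl triflate silylation of a hindered tertiary alcohol blocks retro-aldol opening and iodo-etherification in the following steps and supplies the group that is lost in the pinacol shift of step 10.

Step 5
Reactants: 8 (4S)-4-[(tert-butyldimethylsilyl)oxy]-4-[(2E)-hexa-2,5-dien-3-yl]cyclopent-2-en-1-one
Product: 9 (4S)-4-[(tert-butyldimethylsilyl)oxy]-4-[(2E)-hexa-2,5-dien-3-yl]-2-iodocyclopent-2-en-1-one
Conditions: I2, pyridine, DMAP (cat.), CH2Cl2, rt
Reagents that add atoms: iodine II
Why: Amine-mediated α-iodination of an enone (conjugate addition of the amine, iodination of the enolate, elimination) places the halogen regiospecifically on the α-carbon, the future C3.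

Step 6
Reactants: 9 (4S)-4-[(tert-butyldimethylsilyl)oxy]-4-[(2E)-hexa-2,5-dien-3-yl]-2-iodocyclopent-2-en-1-one
Product: 10 (4S)-4-[(tert-butyldimethylsilyl)oxy]-4-[(2E)-hexa-2,5-dien-3-yl]-2-methoxycyclopent-2-en-1-one
Conditions: CuI (10 mol %), 3,4,7,8-tetramethyl-1,10-phenanthroline (20 mol %), Cs2CO3, MeOH, toluene, 80 °C
Reagents that add atoms: methanol CO
Why: Ullmann-type copper-catalysed C–O coupling of a vinyl iodide with an alcohol replaces iodine by methoxy on the intact alkene, and loss of the silyloxy group through the C5 enolate is not expected because it would create a cyclopentadienone.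

Step 7
Reactants: 10 (4S)-4-[(tert-butyldimethylsilyl)oxy]-4-[(2E)-hexa-2,5-dien-3-yl]-2-methoxycyclopent-2-en-1-one
Product: 11 (4S,5RS)-4-[(tert-butyldimethylsilyl)oxy]-4-[(2E)-hexa-2,5-dien-3-yl]-5-hydroxy-2-methoxycyclopent-2-en-1-one
Conditions: LiN(SiMe3)2, THF, −78 °C; then 2-(phenylsulfonyl)-3-phenyloxaziridine, −78 °C; H2O
Reagents that add atoms: 2-(phenylsulfonyl)-3-phenyloxaziridine O=S(=O)(c1ccccc1)N1OC1c1ccccc1
Why: Only C5 can be deprotonated, and the lithium enolate is hydroxylated by the N-sulfonyloxaziridine (Davis oxidation); the new centre need not be controlled because it becomes planar again in step 10.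

Step 8
Reactants: 11 (4S,5RS)-4-[(tert-butyldimethylsilyl)oxy]-4-[(2E)-hexa-2,5-dien-3-yl]-5-hydroxy-2-methoxycyclopent-2-en-1-one
Product: 12 (4S,5RS)-4-[(tert-butyldimethylsilyl)oxy]-4-[(2E)-hexa-2,5-dien-3-yl]-2,5-dimethoxycyclopent-2-en-1-one
Conditions: MeI, Ag2O, CaSO4, MeCN, rt, dark
Reagents that add atoms: iodomethane CI
Why: Purdie methylation etherifies the α-ketol under non-basic conditions, which avoids acyloin rearrangement and β-elimination.

Step 9
Reactants: 13 4-hydroxy-3,5-dimethoxybenzaldehyde (syringaldehyde)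
Product: 14 4-[(tert-butyldimethylsilyl)oxy]-3,5-dimethoxybenzaldehyde
Conditions: TBSCl, imidazole, DMF, rt
Reagents that add atoms: tert-butyl(chloro)dimethylsilane CC(C)(C)[Si](C)(C)Cl
Why: Imidazole-promoted silylation masks the phenol so that it neither consumes the silyl triflate in step 10 nor is acetylated in step 12, while the silyloxy group still stabilises the benzylic cation.

Step 10
Reactants: 12 (4S,5RS)-4-[(tert-butyldimethylsilyl)oxy]-4-[(2E)-hexa-2,5-dien-3-yl]-2,5-dimethoxycyclopent-2-en-1-one; 14 4-[(tert-butyldimethylsilyl)oxy]-3,5-dimethoxybenzaldehyde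
Product: 18 (1S,5R,6R,7S)-6-{4-[(tert-butyldimethylsilyl)oxy]-3,5-dimethoxyphenyl}-3,5-dimethoxy-7-methyl-1-(prop-2-en-1-yl)bicyclo[3.2.1]oct-2-ene-4,8-dione, via silyl dienol ether 15 (not isolated), via aldol silyl ether 16 (not isolated), via benzylic cation 17 (not isolated)
Conditions: i-Pr2NEt (1.3 equiv), TMSOTf (1.3 equiv), CH2Cl2, 0 °C; then 14 (1.2 equiv), TMSOTf (1.5 equiv), −78 → −20 °C; aq NaHCO3
Reagents that add atoms: trimethylsilyl trifluoromethanesulfonate C[Si](C)(C)OS(=O)(=O)C(F)(F)F (silyl groups of 15 and 16 only; no atom of it remains in 18)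
Why: Proposed new method: TMSOTf/i-Pr2NEt should turn 12 into the 2-silyloxydiene 15, whose C5 adds to the silyl-activated aldehyde 14 (Mukaiyama aldol) to give 16; TMSOTf then ionises this electron-rich benzylic silyl ether to cation 17, the trisubstituted alkene attacks C6 through C7, and the tertiary cation growing at C1 is quenched by migration of the vinylic C2 from C8 to C1 (pinacol shift) with loss of the silyl group from the C8 oxygen, so that ring A of 12 (C2–C3–C4–C5–C8) becomes the six-membered ring C1–C2–C3–C4–C5–C8 of 18. The closest known reaction types are the Prins–pinacol ring-enlarging annulation of 1-alkenylcycloalkanol silyl ethers, which is started by acetal-derived oxocarbenium ions, and the one-pot silyl enol ether formation/Mukaiyama aldol addition; a benzylic cation made by the aldol step itself as the trigger is new. Ring B (C1–C8–C5–C6–C7) is closed by the C6–C7 bond, exo at the cationic carbon and with both alkene carbons inside the new ring (5-endo for the nucleophilic alkene), which is why a stabilised, reversibly formed cation is used; the six-membered ring is not closed at all but results from the 1,2-shift. C5 is dictated by the C8 stereocentre because only the aldol epimer with the benzylic arm cis to the alkenyl group can cyclise while the other should revert by retro-aldol cleavage, C1 follows from the suprafacial shift within the bicyclic frame, C7 (methyl exo) from the E-alkene combined with addition of C6 and C2 to opposite faces of C1=C7 (migrating bond antiperiplanar to the new bond, methyl kept away from the forming three-carbon bridge), and C6 (aryl endo) from the aryl group standing trans to the C7 methyl and away from the C5 methoxy group. The step needs migration of C2 and not of C5 (C5 would give a cyclobutane and C2 is vinylic), attack of C7 and not of C1 or of the allyl group (tertiary cation, five-membered ring), and no ionisation of the tertiary C8–O bond, which is secured because that cation would be an antiaromatic cyclopentadienyl cation in 15 and a cation conjugated to the enone carbonyl in 16 and 17.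

Step 11
Reactants: 18 (1S,5R,6R,7S)-6-{4-[(tert-butyldimethylsilyl)oxy]-3,5-dimethoxyphenyl}-3,5-dimethoxy-7-methyl-1-(prop-2-en-1-yl)bicyclo[3.2.1]oct-2-ene-4,8-dione
Product: 19 (1S,4R,5S,6R,7S)-6-{4-[(tert-butyldimethylsilyl)oxy]-3,5-dimethoxyphenyl}-4-hydroxy-3,5-dimethoxy-7-methyl-1-(prop-2-en-1-yl)bicyclo[3.2.1]oct-2-en-8-one
Conditions: NaBH4, CeCl3·7H2O, MeOH, −78 °C
Reagents that add atoms: none
Why: Luche reduction is 1,2-selective for the enone carbonyl C4 while the hindered bridging ketone C8 is expected to be masked as its hemiketal in methanol, and hydride should add from the face of the C8 bridge because the other face is covered by the endo aryl group, which gives the 4R alcohol.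

Step 12
Reactants: 19 (1S,4R,5S,6R,7S)-6-{4-[(tert-butyldimethylsilyl)oxy]-3,5-dimethoxyphenyl}-4-hydroxy-3,5-dimethoxy-7-methyl-1-(prop-2-en-1-yl)bicyclo[3.2.1]oct-2-en-8-one
Product: 20 (1S,4R,5S,6R,7S)-6-{4-[(tert-butyldimethylsilyl)oxy]-3,5-dimethoxyphenyl}-3,5-dimethoxy-7-methyl-8-oxo-1-(prop-2-en-1-yl)bicyclo[3.2.1]oct-2-en-4-yl acetate
Conditions: Ac2O, DMAP (cat.), pyridine, CH2Cl2, rt
Reagents that add atoms: acetic anhydride CC(=O)OC(C)=O
Why: DMAP-catalysed acylation (nucleophilic catalysis) esterifies the hindered secondary alcohol with retention of configuration.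

Step 13
Reactants: 20 (1S,4R,5S,6R,7S)-6-{4-[(tert-butyldimethylsilyl)oxy]-3,5-dimethoxyphenyl}-3,5-dimethoxy-7-methyl-8-oxo-1-(prop-2-en-1-yl)bicyclo[3.2.1]oct-2-en-4-yl acetate
Product: 21 (1S,4R,5S,6R,7S)-6-(4-hydroxy-3,5-dimethoxyphenyl)-3,5-dimethoxy-7-methyl-8-oxo-1-(prop-2-en-1-yl)bicyclo[3.2.1]oct-2-en-4-yl acetate (target)
Conditions: Bu4NF, AcOH, THF, 0 °C
Reagents that add atoms: none
Why: Buffered fluoride cleaves the aryl silyl ether (desilylation) while acetic acid keeps the medium from cleaving or shifting the acetate.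

**Compound list**

1 | (4R)-4-[(tert-butyldimethylsilyl)oxy]cyclopent-2-en-1-one | O=C1C=C[C@H](O[Si](C)(C)C(C)(C)C)C1 | starting material
2 | prop-1-yn-1-ylmagnesium bromide | CC#C[Mg]Br | starting material
3 | allylmagnesium bromide | C=CC[Mg]Br | starting material
4 | bromomagnesium (1S,4R)-4-[(tert-butyldimethylsilyl)oxy]-1-(prop-1-yn-1-yl)cyclopent-2-en-1-olate (formed in the flask) | CC#C[C@@]1(O[Mg]Br)C=C[C@H](O[Si](C)(C)C(C)(C)C)C1 | intermediate
5 | (1S,4R)-4-[(tert-butyldimethylsilyl)oxy]-1-[(2E)-hexa-2,5-dien-3-yl]cyclopent-2-en-1-ol | C=CC/C(=C\C)[C@@]1(O)C=C[C@H](O[Si](C)(C)C(C)(C)C)C1 | intermediate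
6 | (1S,4R)-1-[(2E)-hexa-2,5-dien-3-yl]cyclopent-2-ene-1,4-diol | C=CC/C(=C\C)[C@@]1(O)C=C[C@H](O)C1 | intermediate
7 | (4S)-4-[(2E)-hexa-2,5-dien-3-yl]-4-hydroxycyclopent-2-en-1-one | C=CC/C(=C\C)[C@@]1(O)C=CC(=O)C1 | intermediate
8 | (4S)-4-[(tert-butyldimethylsilyl)oxy]-4-[(2E)-hexa-2,5-dien-3-yl]cyclopent-2-en-1-one | C=CC/C(=C\C)[C@@]1(O[Si](C)(C)C(C)(C)C)C=CC(=O)C1 | intermediate
9 | (4S)-4-[(tert-butyldimethylsilyl)oxy]-4-[(2E)-hexa-2,5-dien-3-yl]-2-iodocyclopent-2-en-1-one | C=CC/C(=C\C)[C@@]1(O[Si](C)(C)C(C)(C)C)C=C(I)C(=O)C1 | intermediate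
10 | (4S)-4-[(tert-butyldimethylsilyl)oxy]-4-[(2E)-hexa-2,5-dien-3-yl]-2-methoxycyclopent-2-en-1-one | C=CC/C(=C\C)[C@@]1(O[Si](C)(C)C(C)(C)C)C=C(OC)C(=O)C1 | intermediate
11 | (4S,5RS)-4-[(tert-butyldimethylsilyl)oxy]-4-[(2E)-hexa-2,5-dien-3-yl]-5-hydroxy-2-methoxycyclopent-2-en-1-one (both C5 epimers) | C=CC/C(=C\C)[C@@]1(O[Si](C)(C)C(C)(C)C)C=C(OC)C(=O)C1O | intermediate
12 | (4S,5RS)-4-[(tert-butyldimethylsilyl)oxy]-4-[(2E)-hexa-2,5-dien-3-yl]-2,5-dimethoxycyclopent-2-en-1-one (both C5 epimers) | C=CC/C(=C\C)[C@@]1(O[Si](C)(C)C(C)(C)C)C=C(OC)C(=O)C1OC | intermediate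
13 | 4-hydroxy-3,5-dimethoxybenzaldehyde (syringaldehyde) | O=Cc1cc(OC)c(O)c(OC)c1 | starting material
14 | 4-[(tert-butyldimethylsilyl)oxy]-3,5-dimethoxybenzaldehyde | O=Cc1cc(OC)c(O[Si](C)(C)C(C)(C)C)c(OC)c1 | intermediate
15 | tert-butyl({(1S)-1-[(2E)-hexa-2,5-dien-3-yl]-2,4-dimethoxy-3-[(trimethylsilyl)oxy]cyclopenta-2,4-dien-1-yl}oxy)dimethylsilane (silyl dienol ether of 12; formed in the flask) | C=CC/C(=C\C)[C@@]1(O[Si](C)(C)C(C)(C)C)C=C(OC)C(O[Si](C)(C)C)=C1OC | intermediate
16 | (4S,5R)-4-[(tert-butyldimethylsilyl)oxy]-5-[{4-[(tert-butyldimethylsilyl)oxy]-3,5-dimethoxyphenyl}(trimethylsilyloxy)methyl]-4-[(2E)-hexa-2,5-dien-3-yl]-2,5-dimethoxycyclopent-2-en-1-one (productive C5 epimer, both carbinol epimers; formed in the flask) | C=CC/C(=C\C)[C@@]1(O[Si](C)(C)C(C)(C)C)C=C(OC)C(=O)[C@@]1(OC)C(O[Si](C)(C)C)c1cc(OC)c(O[Si](C)(C)C(C)(C)C)c(OC)c1 | intermediate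
17 | benzylic carbenium ion formed from 16 by loss of the trimethylsilyloxy group, as its trifluoromethanesulfonate ion pair (formed in the flask) | C=CC/C(=C\C)[C@@]1(O[Si](C)(C)C(C)(C)C)C=C(OC)C(=O)[C@@]1(OC)[CH+]c1cc(OC)c(O[Si](C)(C)C(C)(C)C)c(OC)c1.[O-]S(=O)(=O)C(F)(F)F | intermediate
18 | (1S,5R,6R,7S)-6-{4-[(tert-butyldimethylsilyl)oxy]-3,5-dimethoxyphenyl}-3,5-dimethoxy-7-methyl-1-(prop-2-en-1-yl)bicyclo[3.2.1]oct-2-ene-4,8-dione | C=CC[C@]12C=C(OC)C(=O)[C@](OC)(C1=O)[C@@H](c1cc(OC)c(O[Si](C)(C)C(C)(C)C)c(OC)c1)[C@@H]2C | intermediate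
19 | (1S,4R,5S,6R,7S)-6-{4-[(tert-butyldimethylsilyl)oxy]-3,5-dimethoxyphenyl}-4-hydroxy-3,5-dimethoxy-7-methyl-1-(prop-2-en-1-yl)bicyclo[3.2.1]oct-2-en-8-one | C=CC[C@]12C=C(OC)[C@@H](O)[C@](OC)(C1=O)[C@@H](c1cc(OC)c(O[Si](C)(C)C(C)(C)C)c(OC)c1)[C@@H]2C | intermediate
20 | (1S,4R,5S,6R,7S)-6-{4-[(tert-butyldimethylsilyl)oxy]-3,5-dimethoxyphenyl}-3,5-dimethoxy-7-methyl-8-oxo-1-(prop-2-en-1-yl)bicyclo[3.2.1]oct-2-en-4-yl acetate | C=CC[C@]12C=C(OC)[C@@H](OC(C)=O)[C@](OC)(C1=O)[C@@H](c1cc(OC)c(O[Si](C)(C)C(C)(C)C)c(OC)c1)[C@@H]2C | intermediate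
21 | (1S,4R,5S,6R,7S)-6-(4-hydroxy-3,5-dimethoxyphenyl)-3,5-dimethoxy-7-methyl-8-oxo-1-(prop-2-en-1-yl)bicyclo[3.2.1]oct-2-en-4-yl acetate | C=CC[C@]12C=C(OC)[C@@H](OC(C)=O)[C@](OC)(C1=O)[C@@H](c1cc(OC)c(O)c(OC)c1)[C@@H]2C | target

**Step count and risks**

Total step count: 13. Longest linear sequence: 12 steps (steps 1–8 and 10–13, from 1).

Steps most likely to fail:

Step 10 (proposed new method). The cation–olefin closure onto the trisubstituted alkene may be slower than retro-aldol loss of the benzylic arm or fragmentation of the C5–C8 bond, or it may occur with poor facial selectivity at C6 and C7. The fallback uses known reaction types in the opposite order of bond formation; it sets out from 12 and 14 and comes back at 18. Aldehyde 14 is converted with HC(OMe)3, MeOH and PPTS into its dimethyl acetal tert-butyl[4-(dimethoxymethyl)-2,6-dimethoxyphenoxy]dimethylsilane F1. Without amine, so that no silyl enol ether forms, 12 and this acetal are treated with TMSOTf and 2,6-di-tert-butyl-4-methylpyridine in CH2Cl2 at −78 °C. In this intermolecular Prins–pinacol reaction the oxocarbenium ion should add to C7 and C2 should migrate from C8 to C1, giving the ring-enlarged monocyclic diketone 6-allyl-6-[1-{4-[(tert-butyldimethylsilyl)oxy]-3,5-dimethoxyphenyl}-1-methoxypropan-2-yl]-2,4-dimethoxycyclohex-4-ene-1,3-dione F2. BF3·OEt2 in CH2Cl2 (−40 → 0 °C) should then ionise the benzylic methyl ether, and the enol of the 2-methoxy-1,3-diketone should close the C5–C6 bond, the acid-mediated closure by which bicyclo[3.2.1]octanoid neolignans form from benzylic cations. In this order C1 rests on chirality transfer from C8 through an open transition state, so the enantiomeric purity of 18 would have to be checked.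

Step 11. Hydride may also attack the strained bridging C8 ketone, so that the chemoselectivity between the two carbonyl groups is lost. The fallback sets out from 18 and comes back at 20. Excess NaBH4 in MeOH/THF (0 °C → rt) should reduce both ketones, C4 again from the face of the C8 bridge, to the 4,8-diol 6-{4-[(tert-butyldimethylsilyl)oxy]-3,5-dimethoxyphenyl}-3,5-dimethoxy-7-methyl-1-(prop-2-en-1-yl)bicyclo[3.2.1]oct-2-ene-4,8-diol F3. Ac2O/pyridine at 0 °C should acetylate only the C4 hydroxyl, because the C8 hydroxyl lies between two quaternary carbons, giving the 8-hydroxy 4-acetate 6-{4-[(tert-butyldimethylsilyl)oxy]-3,5-dimethoxyphenyl}-8-hydroxy-3,5-dimethoxy-7-methyl-1-(prop-2-en-1-yl)bicyclo[3.2.1]oct-2-en-4-yl acetate F4. Dess–Martin periodinane then re-oxidises C8 to the ketone.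

Step 1. The copper-catalysed carbomagnesiation of the hindered tertiary alkoxide may stall or deliver the allyl group to the wrong alkyne carbon. The fallback sets out from 1 and 2 and comes back at 5. After the alkynyl addition the mixture is worked up and the propargylic alcohol (1S,4R)-4-[(tert-butyldimethylsilyl)oxy]-1-(prop-1-yn-1-yl)cyclopent-2-en-1-ol F5 is isolated. Hydroxyl-directed trans-hydroalumination with LiAlH4/AlCl3 in THF places aluminium on the alkyne carbon next to the carbinol; iodinolysis with I2 should then give the iodoalkene (1S,4R)-4-[(tert-butyldimethylsilyl)oxy]-1-[(1Z)-1-iodoprop-1-en-1-yl]cyclopent-2-en-1-ol F6. Stille coupling with allyltributylstannane (Pd(PPh3)4, CuI, DMF, 40 °C) replaces iodine by allyl with retention of the alkene geometry.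

Further compounds
F1 | step 10 | tert-butyl[4-(dimethoxymethyl)-2,6-dimethoxyphenoxy]dimethylsilane | COC(OC)c1cc(OC)c(O[Si](C)(C)C(C)(C)C)c(OC)c1
F2 | step 10 | 6-allyl-6-[1-{4-[(tert-butyldimethylsilyl)oxy]-3,5-dimethoxyphenyl}-1-methoxypropan-2-yl]-2,4-dimethoxycyclohex-4-ene-1,3-dione (quaternary and methyl-bearing carbons configured as C1 and C7 of 18; mixture at the two other sp3 carbons) | C=CC[C@@]1(C=C(OC)C(=O)C(OC)C1=O)[C@@H](C)C(OC)c1cc(OC)c(O[Si](C)(C)C(C)(C)C)c(OC)c1
F3 | step 11 | 6-{4-[(tert-butyldimethylsilyl)oxy]-3,5-dimethoxyphenyl}-3,5-dimethoxy-7-methyl-1-(prop-2-en-1-yl)bicyclo[3.2.1]oct-2-ene-4,8-diol (configured as 19 at C1, C4, C5, C6 and C7; both C8 epimers) | C=CC[C@]12C=C(OC)[C@@H](O)[C@](OC)(C1O)[C@@H](c1cc(OC)c(O[Si](C)(C)C(C)(C)C)c(OC)c1)[C@@H]2C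
F4 | step 11 | 6-{4-[(tert-butyldimethylsilyl)oxy]-3,5-dimethoxyphenyl}-8-hydroxy-3,5-dimethoxy-7-methyl-1-(prop-2-en-1-yl)bicyclo[3.2.1]oct-2-en-4-yl acetate (configured as 20 at C1, C4, C5, C6 and C7; both C8 epimers) | C=CC[C@]12C=C(OC)[C@@H](OC(C)=O)[C@](OC)(C1O)[C@@H](c1cc(OC)c(O[Si](C)(C)C(C)(C)C)c(OC)c1)[C@@H]2C
F5 | step 1 | (1S,4R)-4-[(tert-butyldimethylsilyl)oxy]-1-(prop-1-yn-1-yl)cyclopent-2-en-1-ol | CC#C[C@@]1(O)C=C[C@H](O[Si](C)(C)C(C)(C)C)C1
F6 | step 1 | (1S,4R)-4-[(tert-butyldimethylsilyl)oxy]-1-[(1Z)-1-iodoprop-1-en-1-yl]cyclopent-2-en-1-ol | C/C=C(\I)[C@@]1(O)C=C[C@H](O[Si](C)(C)C(C)(C)C)C1
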